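**Strategy.** Numbering: ring C1 (alkene carbon bearing C7H2OBz), C2 (alkene CH), C3, C4 (free carbinols), C5 (benzoate), C6 (free carbinol). The array O–C6–C1–C7–O is read as a β-keto ester, the product of a diazoacetate insertion into a ketone. The precursor is therefore a cyclopentanone made of C2–C6 only, with C6 as carbonyl and the C3, C4 and C5 oxygens in place, obtained from (R)-4-silyloxycyclopentenone by anti dihydroxylation. In one operation ethyl diazoacetate enlarges this five-membered ring to the six-membered carbocycle and brings in C1 together with C7. Dehydrogenation, hydride reduction and an orthoester-controlled axial benzoylation finish the synthesis.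

Key step: step 3

Remark: compounds 1, 4, 9 and 12 are taken as catalogue chemicals. Where an intermediate that is not isolated carries a centre that is destroyed in the same step (the selenide carbon of 6, the orthoester carbon of 13, the cyclopropane carbons of F2), one epimer is drawn; the other converges on the same product.

Step 1
Reactants: 1 (4R)-4-[(tert-butyldimethylsilyl)oxy]cyclopent-2-en-1-one
Product: 2 (2S,3R,4R)-4-[(tert-butyldimethylsilyl)oxy]-2,3-dihydroxycyclopentan-1-one
Conditions: OsO4 (cat.), N-methylmorpholine N-oxide, citric acid, tBuOH/H2O, rt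
Reagents that add atoms: osmium tetroxide O=[Os](=O)(=O)=O; N-methylmorpholine N-oxide C[N+]1([O-])CCOCC1; water O
Why: OsO4/N-oxide catalytic syn-dihydroxylation (citric-acid-buffered for the electron-poor enone) should add both oxygens to the ring face opposite the C4 silyloxy group, which sets the two new carbinol centres (future C5 and C4) cis to each other and trans to the silyl ether (future C3).

Step 2
Reactants: 2 (2S,3R,4R)-4-[(tert-butyldimethylsilyl)oxy]-2,3-dihydroxycyclopentan-1-one
Product: 3 (3aS,6R,6aR)-6-[(tert-butyldimethylsilyl)oxy]-2,2-dimethyltetrahydro-4H-cyclopenta[d][1,3]dioxol-4-one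
Conditions: 2,2-dimethoxypropane, pyridinium p-toluenesulfonate (cat.), acetone, rt
Reagents that add atoms: 2,2-dimethoxypropane COC(C)(C)OC
Why: Acid-catalysed transacetalisation (acetonide formation) ties the cis-diol into a cis-fused dioxolane, which creates no stereocenter and should protect the oxygenated carbon next to the ketone against epimerisation in the later steps.

Step 3
Reactants: 3 (3aS,6R,6aR)-6-[(tert-butyldimethylsilyl)oxy]-2,2-dimethyltetrahydro-4H-cyclopenta[d][1,3]dioxol-4-one; 4 ethyl diazoacetate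
Product: 5 ethyl (3aS,7R,7aR)-7-[(tert-butyldimethylsilyl)oxy]-2,2-dimethyl-4-oxohexahydro-1,3-benzodioxole-5-carboxylate (β-keto ester, drawn as its enol)
Conditions: BF3·OEt2 (1.2 equiv), CH2Cl2, −78 → 0 °C; NaHCO3 quench
Reagents that add atoms: ethyl diazoacetate CCOC(=O)C=[N+]=[N-]
Why: This is the Lewis-acid-promoted diazoacetate homologation of a cyclic ketone (Tiffeneau–Demjanov-type ring enlargement): the diazo carbon adds to the BF3-activated carbonyl of 3 and the β-oxido diazonium ion loses N2 with a 1,2-shift of a ring C–C bond, so that the diazo carbon becomes ring atom C1 and its ester carbon becomes C7. No ring is closed; the existing five-membered ring (C2–C6) is enlarged to the six-membered ring by insertion of C1 between C6 and C2. The step needs migration of the CH2 carbon (C2) and not of the acetal-bearing methine (C5); the electron-withdrawing α-oxygen and the higher substitution at C5 both disfavour migration of C5. A second homologation should be suppressed because the product is an enolised β-keto ester that is inert to the diazo ester. The only new sp3 centre (C1) is enolised and is removed in step 4, and the three existing stereocenters (C3, C4, C5) are not involved.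

Step 4
Reactants: 5 ethyl (3aS,7R,7aR)-7-[(tert-butyldimethylsilyl)oxy]-2,2-dimethyl-4-oxohexahydro-1,3-benzodioxole-5-carboxylate
Product: 7 ethyl (3aS,7R,7aR)-7-[(tert-butyldimethylsilyl)oxy]-2,2-dimethyl-4-oxo-3a,4,7,7a-tetrahydro-1,3-benzodioxole-5-carboxylate, via α-phenylselanyl β-keto ester 6 (not isolated)
Conditions: PhSeCl, pyridine, CH2Cl2, 0 °C; then 30% H2O2 (2.5 equiv), 0 °C → rt; used after a short silica plug
Reagents that add atoms: none
Why: α-Selenenylation of the β-keto ester enol followed by selenoxide syn-elimination can only eliminate toward the C2 hydrogens, which should place the double bond at C1=C2 and creates no stereocenter.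

Step 5
Reactants: 7 ethyl (3aS,7R,7aR)-7-[(tert-butyldimethylsilyl)oxy]-2,2-dimethyl-4-oxo-3a,4,7,7a-tetrahydro-1,3-benzodioxole-5-carboxylate
Product: 8 (3aR,4R,7R,7aR)-7-[(tert-butyldimethylsilyl)oxy]-5-(hydroxymethyl)-2,2-dimethyl-3a,4,7,7a-tetrahydro-1,3-benzodioxol-4-ol
Conditions: iBu2AlH (5 equiv), CH2Cl2, −78 → −40 °C; Rochelle-salt work-up
Reagents that add atoms: none
Why: The aluminium hydride should reduce the ketone in 1,2-fashion and the ester to the primary alcohol in one operation, with hydride attacking C6 from the convex face, anti to the adjacent C5–O bond of the cis-fused dioxolane (Felkin–Anh sense), which sets the C6 carbinol cis to O5.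

Step 6
Reactants: 8 (3aR,4R,7R,7aR)-7-[(tert-butyldimethylsilyl)oxy]-5-(hydroxymethyl)-2,2-dimethyl-3a,4,7,7a-tetrahydro-1,3-benzodioxol-4-ol; 9 benzoyl chloride
Product: 10 [(3aR,4R,7R,7aR)-7-[(tert-butyldimethylsilyl)oxy]-4-hydroxy-2,2-dimethyl-3a,4,7,7a-tetrahydro-1,3-benzodioxol-5-yl]methyl benzoate
Conditions: BzCl (1.05 equiv), 2,4,6-collidine, CH2Cl2, −40 → −20 °C
Reagents that add atoms: benzoyl chloride O=C(Cl)c1ccccc1
Why: Kinetically controlled esterification should acylate the unhindered primary allylic hydroxyl in preference to the secondary C6 hydroxyl, which is flanked by the substituted alkene carbon and the dioxolane; no stereocenter is touched.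

Step 7
Reactants: 10 [(3aR,4R,7R,7aR)-7-[(tert-butyldimethylsilyl)oxy]-4-hydroxy-2,2-dimethyl-3a,4,7,7a-tetrahydro-1,3-benzodioxol-5-yl]methyl benzoate
Product: 11 [(3R,4S,5R,6R)-3,4,5,6-tetrahydroxycyclohex-1-en-1-yl]methyl benzoate
Conditions: CF3CO2H/H2O (9:1), 0 °C → rt
Reagents that add atoms: none
Why: Aqueous-acid hydrolysis (global acetal and silyl ether deprotection) cleaves the acetonide at the acetal carbon and the silyl ether at silicon, so all four carbinol configurations are retained, while the primary benzoate should be stable to these conditions.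

Step 8
Reactants: 11 [(3R,4S,5R,6R)-3,4,5,6-tetrahydroxycyclohex-1-en-1-yl]methyl benzoate; 12 trimethyl orthobenzoate
Product: 14 [(3R,4S,5R,6R)-5-(benzoyloxy)-3,4,6-trihydroxycyclohex-1-en-1-yl]methyl benzoate, via cyclic 4,5-orthobenzoate 13 (not isolated)
Conditions: PhC(OMe)3 (1.2 equiv), camphorsulfonic acid (cat.), MeCN, rt; then AcOH/H2O (4:1), 0 °C
Reagents that add atoms: trimethyl orthobenzoate COC(OC)(OC)c1ccccc1; water O
Why: Acid-catalysed orthoester exchange should engage a cis-vicinal diol (the trans-3,4-diol would need a strained trans-fused dioxolane), and mild aqueous acid then opens the cyclic hemi-orthoester under stereoelectronic control to the axial ester and the equatorial alcohol (orthoester hydrolysis, axial-ester rule); O5 is the only axial oxygen of the preferred half-chair (the alternative half-chair would place O4 and O6 syn-diaxial), so the benzoate should end on O5, also if the orthoester forms at O5/O6 instead of O4/O5.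

**Compound list**

1 | (4R)-4-[(tert-butyldimethylsilyl)oxy]cyclopent-2-en-1-one | O=C1C=C[C@H](O[Si](C)(C)C(C)(C)C)C1 | starting material
2 | (2S,3R,4R)-4-[(tert-butyldimethylsilyl)oxy]-2,3-dihydroxycyclopentan-1-one | O=C1C[C@@H](O[Si](C)(C)C(C)(C)C)[C@H](O)[C@@H]1O | intermediate
3 | (3aS,6R,6aR)-6-[(tert-butyldimethylsilyl)oxy]-2,2-dimethyltetrahydro-4H-cyclopenta[d][1,3]dioxol-4-one | O=C1C[C@@H](O[Si](C)(C)C(C)(C)C)[C@@H]2OC(C)(C)O[C@H]12 | intermediate
4 | ethyl diazoacetate | CCOC(=O)C=[N+]=[N-] | starting material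
5 | ethyl (3aS,7R,7aR)-7-[(tert-butyldimethylsilyl)oxy]-2,2-dimethyl-4-oxohexahydro-1,3-benzodioxole-5-carboxylate (enol tautomer drawn) | CCOC(=O)C1=C(O)[C@H]2OC(C)(C)O[C@H]2[C@H](O[Si](C)(C)C(C)(C)C)C1 | intermediate
6 | ethyl (3aS,5S,7R,7aR)-7-[(tert-butyldimethylsilyl)oxy]-2,2-dimethyl-4-oxo-5-(phenylselanyl)hexahydro-1,3-benzodioxole-5-carboxylate (selenium anti to the dioxolane drawn) | CCOC(=O)[C@]1([Se]c2ccccc2)C[C@@H](O[Si](C)(C)C(C)(C)C)[C@@H]2OC(C)(C)O[C@@H]2C1=O | intermediate (not isolated)
7 | ethyl (3aS,7R,7aR)-7-[(tert-butyldimethylsilyl)oxy]-2,2-dimethyl-4-oxo-3a,4,7,7a-tetrahydro-1,3-benzodioxole-5-carboxylate | CCOC(=O)C1=C[C@@H](O[Si](C)(C)C(C)(C)C)[C@@H]2OC(C)(C)O[C@@H]2C1=O | intermediate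
8 | (3aR,4R,7R,7aR)-7-[(tert-butyldimethylsilyl)oxy]-5-(hydroxymethyl)-2,2-dimethyl-3a,4,7,7a-tetrahydro-1,3-benzodioxol-4-ol | OCC1=C[C@@H](O[Si](C)(C)C(C)(C)C)[C@@H]2OC(C)(C)O[C@@H]2[C@@H]1O | intermediate
9 | benzoyl chloride | O=C(Cl)c1ccccc1 | starting material
10 | [(3aR,4R,7R,7aR)-7-[(tert-butyldimethylsilyl)oxy]-4-hydroxy-2,2-dimethyl-3a,4,7,7a-tetrahydro-1,3-benzodioxol-5-yl]methyl benzoate | O=C(OCC1=C[C@@H](O[Si](C)(C)C(C)(C)C)[C@@H]2OC(C)(C)O[C@@H]2[C@@H]1O)c1ccccc1 | intermediate
11 | [(3R,4S,5R,6R)-3,4,5,6-tetrahydroxycyclohex-1-en-1-yl]methyl benzoate | O=C(OCC1=C[C@@H](O)[C@H](O)[C@H](O)[C@@H]1O)c1ccccc1 | intermediate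
12 | trimethyl orthobenzoate | COC(OC)(OC)c1ccccc1 | starting material
13 | cyclic 4,5-O-[methoxy(phenyl)methylene] orthobenzoate of tetrol 11, O3 and O6 free, 7-benzoate (exo-phenyl epimer drawn) | O=C(OCC1=C[C@@H](O)[C@@H]2O[C@@](OC)(c3ccccc3)O[C@@H]2[C@@H]1O)c1ccccc1 | intermediate (not isolated)
14 | [(3R,4S,5R,6R)-5-(benzoyloxy)-3,4,6-trihydroxycyclohex-1-en-1-yl]methyl benzoate | O=C(OCC1=C[C@@H](O)[C@H](O)[C@H](OC(=O)c2ccccc2)[C@@H]1O)c1ccccc1 | target

**Totals.** Total step count: 8. Longest linear sequence: 8 steps (from 1).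

**Steps most likely to fail**

Step 3 (key step). What may go wrong: under BF3 the acetonide may be lost or silanol eliminated from the β-silyloxy ketone, or the oxygenated α-carbon may migrate in competition. The fallback sets out from 3 and comes back at 8, and still enlarges the five-membered ring by one carbon. Kinetic enol silylation toward the CH2 carbon (LiN(SiMe3)2, Me3SiCl present from the start, THF, −78 °C) should give the trimethylsilyl enol ether F1. Dibromocarbene (CHBr3, KOtBu, pentane, −30 °C → rt) should add to the enol ether to give the dibromocyclopropane F2 (not isolated), which opens with loss of bromotrimethylsilane to the ring-enlarged 2-bromoenone F3; the enol ether fixes where the new carbon enters. Stille coupling with tributyl(hydroxymethyl)stannane (Pd(PPh3)4, dioxane, 90 °C) should give the hydroxymethyl enone F4. Luche reduction (NaBH4, CeCl3·7H2O, MeOH, −78 °C) then returns diol 8.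

Step 5. What may go wrong: conjugate hydride delivery to the doubly activated C1=C2 bond, or reduction of the ester before the ketone with loss of facial control at C6. The fallback sets out from 7 and comes back at 8 by a staged reduction. Luche conditions (NaBH4, CeCl3·7H2O, MeOH, −78 °C) should reduce only the ketone, in 1,2-fashion and anti to the dioxolane, to the hydroxy enoate F5. iBu2AlH (CH2Cl2, −78 °C) then reduces the now ordinary unsaturated ester to 8.

Step 8. What may go wrong: orthoester exchange at the trans-3,4-diol, or benzoyl migration from the axial O5 to the equatorial O4 or O6 during hydrolysis, leading to regioisomeric monobenzoates. The fallback sets out from 10 and comes back at 14; it replaces stereoelectronic control by protecting-group differentiation. Selective acetonide hydrolysis (AcOH/H2O 4:1, 40 °C, silyl ether retained) should give the triol F6. tBu2Si(OTf)2 with 2,6-lutidine (CH2Cl2, 0 °C) should bridge the cis-1,3-related O4 and O6 to give the cyclic silylene F7, in which the ring has flipped and O5 is the only free, now equatorial, hydroxyl. BzCl, 4-dimethylaminopyridine and pyridine should give the dibenzoate F8. HF·pyridine in THF then removes both silicon groups to give 14.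

**Further compounds**

F1 | step 3 | trimethylsilyl enol ether of 3 (enol double bond toward the CH2 carbon) | C[Si](C)(C)OC1=C[C@@H](O[Si](C)(C)C(C)(C)C)[C@@H]2OC(C)(C)O[C@H]12
F2 | step 3 | 6,6-dibromo-1-(trimethylsilyloxy)bicyclo[3.1.0]hexane adduct of F1 (cyclopropane anti to the tert-butyldimethylsilyloxy group drawn) | C[Si](C)(C)O[C@@]12C(Br)(Br)[C@@H]1[C@@H](O[Si](C)(C)C(C)(C)C)[C@@H]1OC(C)(C)O[C@@H]12
F3 | step 3 | (3aS,7R,7aR)-5-bromo-7-[(tert-butyldimethylsilyl)oxy]-2,2-dimethyl-7,7a-dihydro-1,3-benzodioxol-4(3aH)-one | O=C1C(Br)=C[C@@H](O[Si](C)(C)C(C)(C)C)[C@@H]2OC(C)(C)O[C@H]12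
F4 | step 3 | (3aS,7R,7aR)-7-[(tert-butyldimethylsilyl)oxy]-5-(hydroxymethyl)-2,2-dimethyl-7,7a-dihydro-1,3-benzodioxol-4(3aH)-one | O=C1C(CO)=C[C@@H](O[Si](C)(C)C(C)(C)C)[C@@H]2OC(C)(C)O[C@H]12
F5 | step 5 | ethyl (3aR,4R,7R,7aR)-7-[(tert-butyldimethylsilyl)oxy]-4-hydroxy-2,2-dimethyl-3a,4,7,7a-tetrahydro-1,3-benzodioxole-5-carboxylate | CCOC(=O)C1=C[C@@H](O[Si](C)(C)C(C)(C)C)[C@@H]2OC(C)(C)O[C@@H]2[C@@H]1O
F6 | step 8 | [(3R,4R,5R,6R)-3-[(tert-butyldimethylsilyl)oxy]-4,5,6-trihydroxycyclohex-1-en-1-yl]methyl benzoate | O=C(OCC1=C[C@@H](O[Si](C)(C)C(C)(C)C)[C@H](O)[C@H](O)[C@@H]1O)c1ccccc1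
F7 | step 8 | 4,6-O-(di-tert-butylsilanediyl) derivative of F6 (O5 free) | O=C(OCC1=C[C@@H](O[Si](C)(C)C(C)(C)C)[C@@H]2O[Si](C(C)(C)C)(C(C)(C)C)O[C@H]1[C@H]2O)c1ccccc1
F8 | step 8 | 5-O-benzoate of F7 | O=C(OCC1=C[C@@H](O[Si](C)(C)C(C)(C)C)[C@@H]2O[Si](C(C)(C)C)(C(C)(C)C)O[C@H]1[C@H]2OC(=O)c1ccccc1)c1ccccc1
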